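**Strategy.** The ring carbon C1 (the CH between the quaternary, pyranone-bearing C6 and the epoxide carbon C2) is joined to the vinyl carbon of the side chain by an allenyl ether Claisen rearrangement. The precursor is a mirror-symmetric cyclohexa-2,5-dienyl propargyl ether, built by Birch reductive methylation of 3,5-dimethylbenzoic acid. Base-mediated isomerisation to the allenyl ether and a suprafacial [3,3] shift turn the C3–O bond into the C1–C bond cis to the pyranone, move the ring alkene to C2=C3 (the later epoxide) and unveil a 2-substituted acrolein for the closing syn-aldol. The step exploits the 1,3-relationship of C1 and the oxygen-bearing C3 in the six-membered ring.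

Key step: step 8

Ring numbering used throughout: C1 (CH bearing the side chain), C2 and C3 (epoxide carbons, C2 with methyl), C4=C5 (alkene, C4 with methyl), C6 (quaternary, methyl and pyranone).

Remark on stereochemistry: compounds 10–12 are achiral (mirror plane through C3 and C6), so step 8 should give 13 as a racemate of fixed relative configuration. The absolute configuration is introduced in step 10, where an enantiopure enol borinate should convert the two enantiomers of 14 into separable diastereomers, at the cost of half the material.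

Assumption: the (Z)-enol borinate made with (+)-Ipc2BOTf (from (−)-α-pinene) is taken to add to the Re face of the aldehyde, as the (4R,5R) configuration requires. If the sense of induction is the opposite one, the enantiomeric reagent is used.

**Step 1**
Reactants: 1 3,5-dimethylbenzoic acid
Product: 2 1,3,5-trimethylcyclohexa-2,5-diene-1-carboxylic acid
Conditions: Li, NH3(l)/THF, −78 °C; MeI, −78 °C to rt; aq. HCl
Reagents that add atoms: iodomethane, CI
Why: Dissolving-metal (Birch) reduction of the benzoate places the carbanion at the carboxyl-bearing carbon and leaves the two methyl groups on the remaining alkenes, and this enolate is C-methylated in the same flask (Birch reductive alkylation), the product keeping a mirror plane so that no stereocenter arises.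

**Step 2**
Reactants: 2 1,3,5-trimethylcyclohexa-2,5-diene-1-carboxylic acid; 3 methyl 2-methyl-3-oxopentanoate
Product: 6 methyl 2,4-dimethyl-3,5-dioxo-5-(1,3,5-trimethylcyclohexa-2,5-dien-1-yl)pentanoate, via acyl imidazole 4 (not isolated), via ketoester dianion 5 (not isolated)
Conditions: 2, 1,1'-carbonyldiimidazole, THF, rt; separately 3, NaH then n-BuLi, THF, 0 °C; combine at −78 °C to 0 °C; aq. NH4Cl
Reagents that add atoms: 1,1'-carbonyldiimidazole, O=C(n1ccnc1)n1ccnc1 (gives the imidazolyl group of intermediate 4; no atom of it remains in 6)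
Why: The terminal carbanion of the β-keto ester dianion is its most nucleophilic site and is C-acylated by the non-enolisable acyl imidazole (Claisen-type acylation), the product surviving as its stabilised enolate; the two CH(CH3) centres form without control because both become sp2 in step 3.

**Step 3**
Reactants: 6 methyl 2,4-dimethyl-3,5-dioxo-5-(1,3,5-trimethylcyclohexa-2,5-dien-1-yl)pentanoate
Product: 7 4-hydroxy-3,5-dimethyl-6-(1,3,5-trimethylcyclohexa-2,5-dien-1-yl)-2H-pyran-2-one
Conditions: DBU, PhMe, rt to 60 °C; dilute aq. HCl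
Reagents that add atoms: none
Why: DBU enolises the 3,5-diketo ester and the enol oxygen of the ketone next to the quaternary carbon closes onto the methyl ester (6-exo-trig lactonisation), the aromatic 4-hydroxy-2-pyranone being the thermodynamic sink.

**Step 4**
Reactants: 7 4-hydroxy-3,5-dimethyl-6-(1,3,5-trimethylcyclohexa-2,5-dien-1-yl)-2H-pyran-2-one
Product: 8 2-methoxy-3,5-dimethyl-6-(1,3,5-trimethylcyclohexa-2,5-dien-1-yl)-4H-pyran-4-one
Conditions: MeOTf, CH2Cl2, rt; aq. NaHCO3
Reagents that add atoms: methyl trifluoromethanesulfonate, COS(=O)(=O)C(F)(F)F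
Why: The hard methylating agent alkylates the lactone carbonyl oxygen of the neutral hydroxypyranone, and proton loss from the resulting 2-methoxy-4-hydroxypyrylium salt, which also keeps the triflic acid away from the diene until the bicarbonate wash, gives the 2-methoxy-4-pyranone (regioselective O-methylation).

**Step 5**
Reactants: 8 2-methoxy-3,5-dimethyl-6-(1,3,5-trimethylcyclohexa-2,5-dien-1-yl)-4H-pyran-4-one
Product: 9 2-methoxy-3,5-dimethyl-6-(1,3,5-trimethyl-4-oxocyclohexa-2,5-dien-1-yl)-4H-pyran-4-one
Conditions: CrO3 (cat.), t-BuOOH, CH2Cl2, 0 °C to rt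
Reagents that add atoms: tert-butyl hydroperoxide, CC(C)(C)OO
Why: The doubly allylic CH2 has by far the weakest C–H bonds and its pentadienyl termini are shielded by the quaternary carbon, so chromium-catalysed hydroperoxide oxidation (allylic oxidation) should functionalise C3 and give the cross-conjugated dienone.

**Step 6**
Reactants: 9 2-methoxy-3,5-dimethyl-6-(1,3,5-trimethyl-4-oxocyclohexa-2,5-dien-1-yl)-4H-pyran-4-one
Product: 10 6-(cis-4-hydroxy-1,3,5-trimethylcyclohexa-2,5-dien-1-yl)-2-methoxy-3,5-dimethyl-4H-pyran-4-one (hydroxyl cis to the pyranone)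
Conditions: NaBH4, CeCl3·7H2O, MeOH, −40 °C; base-washed silica
Reagents that add atoms: none
Why: Luche conditions effect clean 1,2-reduction of the dienone while the vinylogous carbonate carbonyl of the pyranone is inert, and hydride should enter at C3 from the face of the small C6 methyl group, away from the pyranone, so that the hydroxyl ends cis to the pyranone (substrate-controlled Luche reduction; any trans isomer is removed by chromatography and reoxidised with MnO2).

**Step 7**
Reactants: 10 6-(cis-4-hydroxy-1,3,5-trimethylcyclohexa-2,5-dien-1-yl)-2-methoxy-3,5-dimethyl-4H-pyran-4-one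
Product: 11 2-methoxy-3,5-dimethyl-6-[cis-1,3,5-trimethyl-4-(prop-2-yn-1-yloxy)cyclohexa-2,5-dien-1-yl]-4H-pyran-4-one
Conditions: NaH, propargyl bromide, Bu4NI (cat.), THF/DMF, 0 °C to rt
Reagents that add atoms: 3-bromoprop-1-yne (propargyl bromide), C#CCBr
Why: Williamson etherification takes place at the primary propargylic carbon of the bromide, so the carbinol centre and its cis relationship to the pyranone are untouched.

**Step 8**
Reactants: 11 2-methoxy-3,5-dimethyl-6-[cis-1,3,5-trimethyl-4-(prop-2-yn-1-yloxy)cyclohexa-2,5-dien-1-yl]-4H-pyran-4-one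
Product: 13 rac-2-[6-(6-methoxy-3,5-dimethyl-4-oxo-4H-pyran-2-yl)-2,4,6-trimethylcyclohexa-2,4-dien-1-yl]prop-2-enal (propenal unit cis to the pyranone), via allenyl ether 12 (not isolated)
Conditions: t-BuOK (0.3 equiv), THF, 0 °C to rt; pH 7 buffer wash; PhMe (0.02 M), BHT, 100 °C
Reagents that add atoms: none
Why: Catalytic potassium tert-butoxide moves the propargylic proton to give the alkoxyallene 12 (propargyl–allenyl isomerisation), whose O–CH=C unit and the ring C1=C2–C3 allyl unit form an allyl vinyl ether that undergoes a concerted suprafacial [3,3] sigmatropic shift on heating. The closest known reaction type is the Claisen rearrangement of allyl allenyl ethers to 2-methylene-4-pentenals. No ring is closed: the C3–O bond is exchanged for the bond from C1 to the central allene carbon, the ring alkene moves to C2=C3 in conjugation with C4=C5, and the allene becomes the 1,1-disubstituted alkene plus the aldehyde. The new stereocenter C1 is controlled by the carbinol configuration, since the carbon is delivered to the ring face that carried the oxygen, that is cis to the pyranone on the adjacent quaternary C6, the face an external nucleophile would avoid. The two allyl termini C1 and C5 are enantiotopic, so there is no regiochemical issue but the product is racemic; the step needs the isomerisation to stop at the allene and the base-sensitive, doubly allylic C1–H of the enal to survive, which the catalytic base, its removal before heating and a dilute, radical-inhibited thermolysis should secure.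

**Step 9**
Reactants: 13 rac-2-[6-(6-methoxy-3,5-dimethyl-4-oxo-4H-pyran-2-yl)-2,4,6-trimethylcyclohexa-2,4-dien-1-yl]prop-2-enal
Product: 14 rac-2-[4-(6-methoxy-3,5-dimethyl-4-oxo-4H-pyran-2-yl)-2,4,6-trimethyl-7-oxabicyclo[4.1.0]hept-2-en-5-yl]prop-2-enal (epoxide oxygen trans to the propenal unit and to the pyranone)
Conditions: dimethyldioxirane (1.05 equiv), acetone, −30 °C
Reagents that add atoms: dimethyldioxirane, CC1(C)OO1
Why: Dimethyldioxirane is a neutral electrophilic oxidant that leaves the electron-poor enal and pyranone alkenes alone and should attack the diene at C2=C3 from the lower face, because the upper face carries the C1 and C6 substituents and the lower face of C4=C5 is shielded by the C6 methyl group, which sets the epoxide oxygen trans to the C1 chain (substrate-controlled epoxidation).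

**Step 10**
Reactants: 14 rac-2-[4-(6-methoxy-3,5-dimethyl-4-oxo-4H-pyran-2-yl)-2,4,6-trimethyl-7-oxabicyclo[4.1.0]hept-2-en-5-yl]prop-2-enal; 15 pentan-3-one
Product: 18 CNP0233636.2 (4R,5R)-5-hydroxy-6-[4-(6-methoxy-3,5-dimethyl-4-oxo-4H-pyran-2-yl)-2,4,6-trimethyl-7-oxabicyclo[4.1.0]hept-2-en-5-yl]-4-methylhept-6-en-3-one, via enol borinate 16 (not isolated), via boron aldolate 17 (not isolated)
Conditions: 15, (+)-Ipc2BOTf, i-Pr2NEt, CH2Cl2, −78 °C; 14, −78 to −20 °C; H2O2, pH 7 buffer, MeOH, 0 °C; chromatographic separation of the diastereomers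
Reagents that add atoms: (+)-diisopinocampheylboron triflate, FC(F)(F)S(=O)(=O)OB([C@H]1C[C@H]2C[C@@H]([C@@H]1C)C2(C)C)[C@H]1C[C@H]2C[C@@H]([C@@H]1C)C2(C)C (boron and ligands are carried by intermediates 16 and 17 only; no atom of it remains in 18)
Why: The (Z)-enol diisopinocampheylborinate of pentan-3-one adds to the 2-substituted acrolein through a closed chair transition state, which gives the 4,5-syn aldol with both new centres set by the isopinocampheyl ligands (reagent-controlled boron aldol reaction), so that racemic 14 should give two diastereomers from which the target, the one derived from the aldehyde enantiomer drawn for 14, is separated.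

**Compound list**
1 | 3,5-dimethylbenzoic acid | Cc1cc(C)cc(c1)C(=O)O | starting material
2 | 1,3,5-trimethylcyclohexa-2,5-diene-1-carboxylic acid (achiral) | CC1=CC(C)(C(=O)O)C=C(C)C1 | intermediate
3 | methyl 2-methyl-3-oxopentanoate (racemic; its stereocentre is lost in step 3) | CCC(=O)C(C)C(=O)OC | starting material
4 | 1-(1,3,5-trimethylcyclohexa-2,5-diene-1-carbonyl)-1H-imidazole | CC1=CC(C)(C(=O)n2ccnc2)C=C(C)C1 | intermediate (not isolated)
5 | sodium lithium dianion (bis-enolate) of 3 | CC=C([O-])C(C)=C([O-])OC.[Na+].[Li+] | intermediate (not isolated)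
6 | methyl 2,4-dimethyl-3,5-dioxo-5-(1,3,5-trimethylcyclohexa-2,5-dien-1-yl)pentanoate (mixture of diastereomers and enol forms; both stereocentres are lost in step 3) | COC(=O)C(C)C(=O)C(C)C(=O)C1(C)C=C(C)CC(C)=C1 | intermediate
7 | 4-hydroxy-3,5-dimethyl-6-(1,3,5-trimethylcyclohexa-2,5-dien-1-yl)-2H-pyran-2-one | CC1=CC(C)(c2oc(=O)c(C)c(O)c2C)C=C(C)C1 | intermediate
8 | 2-methoxy-3,5-dimethyl-6-(1,3,5-trimethylcyclohexa-2,5-dien-1-yl)-4H-pyran-4-one | CC1=CC(C)(c2oc(OC)c(C)c(=O)c2C)C=C(C)C1 | intermediate
9 | 2-methoxy-3,5-dimethyl-6-(1,3,5-trimethyl-4-oxocyclohexa-2,5-dien-1-yl)-4H-pyran-4-one | CC1=CC(C)(c2oc(OC)c(C)c(=O)c2C)C=C(C)C1=O | intermediate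
10 | 6-(cis-4-hydroxy-1,3,5-trimethylcyclohexa-2,5-dien-1-yl)-2-methoxy-3,5-dimethyl-4H-pyran-4-one (hydroxyl cis to the pyranone; achiral) | O[C@@H]1C(C)=C[C@](C)(c2oc(OC)c(C)c(=O)c2C)C=C1C | intermediate
11 | 2-methoxy-3,5-dimethyl-6-[cis-1,3,5-trimethyl-4-(prop-2-yn-1-yloxy)cyclohexa-2,5-dien-1-yl]-4H-pyran-4-one (achiral) | C#CCO[C@@H]1C(C)=C[C@](C)(c2oc(OC)c(C)c(=O)c2C)C=C1C | intermediate
12 | 2-methoxy-3,5-dimethyl-6-[cis-1,3,5-trimethyl-4-(propa-1,2-dien-1-yloxy)cyclohexa-2,5-dien-1-yl]-4H-pyran-4-one (achiral) | C=C=CO[C@@H]1C(C)=C[C@](C)(c2oc(OC)c(C)c(=O)c2C)C=C1C | intermediate (not isolated)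
13 | rac-2-[6-(6-methoxy-3,5-dimethyl-4-oxo-4H-pyran-2-yl)-2,4,6-trimethylcyclohexa-2,4-dien-1-yl]prop-2-enal, propenal cis to the pyranone (racemate; the SMILES shows the enantiomer that leads to 18) | C=C(C=O)[C@H]1C(C)=CC(C)=C[C@@]1(C)c1oc(OC)c(C)c(=O)c1C | intermediate
14 | rac-2-[4-(6-methoxy-3,5-dimethyl-4-oxo-4H-pyran-2-yl)-2,4,6-trimethyl-7-oxabicyclo[4.1.0]hept-2-en-5-yl]prop-2-enal, epoxide oxygen trans to propenal and pyranone (racemate; the SMILES shows the enantiomer that leads to 18) | C=C(C=O)[C@H]1[C@]2(C)O[C@@H]2C(C)=C[C@@]1(C)c1oc(OC)c(C)c(=O)c1C | intermediate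
15 | pentan-3-one | CCC(=O)CC | starting material
16 | (Z)-pent-2-en-3-yl bis[(+)-isopinocampheyl]borinate | CC/C(=C/C)OB([C@H]1C[C@H]2C[C@@H]([C@@H]1C)C2(C)C)[C@H]1C[C@H]2C[C@@H]([C@@H]1C)C2(C)C | intermediate (not isolated)
17 | O-bis[(+)-isopinocampheyl]boryl aldolate of 18 | C=C([C@H](OB([C@H]2C[C@H]3C[C@@H]([C@@H]2C)C3(C)C)[C@H]2C[C@H]3C[C@@H]([C@@H]2C)C3(C)C)[C@@H](C)C(=O)CC)[C@H]1[C@]2(C)O[C@@H]2C(C)=C[C@@]1(C)c1oc(OC)c(C)c(=O)c1C | intermediate (not isolated)
18 | CNP0233636.2, (4R,5R)-5-hydroxy-6-[4-(6-methoxy-3,5-dimethyl-4-oxo-4H-pyran-2-yl)-2,4,6-trimethyl-7-oxabicyclo[4.1.0]hept-2-en-5-yl]-4-methylhept-6-en-3-one (side chain cis to the pyranone, epoxide oxygen trans to both) | C=C([C@H](O)[C@@H](C)C(=O)CC)[C@H]1[C@]2(C)O[C@@H]2C(C)=C[C@@]1(C)c1oc(OC)c(C)c(=O)c1C | target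

Total step count: 10. Longest linear sequence: 10 steps (from 1).

**Steps most likely to fail**

Step 9. The epoxidation may lose site selectivity (attack at C4=C5 or double epoxidation), the aldehyde may be oxidised, and the vinyl epoxide may open during handling or in the following boron aldol. The fallback reverses the order and replaces substrate control by catalyst control. It sets out from 13, which is taken through the boron aldol of step 10 first, by way of the boron aldolate F1, to the diene aldol F2 after separation of its diastereomer. F2 is then epoxidised under Shi conditions (fructose-derived ketone catalyst, Oxone, K2CO3 buffer, MeCN/dimethoxymethane, 0 °C), using the catalyst enantiomer matched to the lower face of C2=C3. The bulky chiral dioxirane should ignore the 1,1-disubstituted alkene of the side chain and the alkene next to the quaternary carbon. The route is rejoined at 18.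

Step 6. Hydride delivery may show poor or reversed facial selectivity, because the controlling centre C6 lies across the ring from the carbonyl. The fallback accepts whatever the reduction gives and corrects the carbinol centre by inversion. It sets out from 9; if the trans-dienol F3 predominates, it is subjected to Mitsunobu esterification (4-nitrobenzoic acid, PPh3, diisopropyl azodicarboxylate, THF, 0 °C), which should give the inverted cis 4-nitrobenzoate F4. Methanolysis (K2CO3, MeOH) returns to the route at 10.

Step 8. The base may carry the isomerisation past the allene to the 1-propynyl ether or remove the doubly allylic C3–H, and the enal may dimerise or lose its C1 configuration by hydrogen shift during thermolysis. The fallback avoids strong base and forms the enal last. It sets out from 10, which is converted by transfer vinylation (butyl vinyl ether, Pd(OCOCF3)2, 4,7-diphenyl-1,10-phenanthroline, Et3N, 75 °C) into the vinyl ether F5. A thermal Claisen rearrangement (PhMe, sealed tube, 150 °C) should give, with the same suprafacial delivery, the aldehyde F6. Amine-catalysed α-methylenation (aqueous formaldehyde, pyrrolidine and propionic acid as catalysts, i-PrOH, 45 °C) returns to the route at 13.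

**Further compounds**
F1 | step 9 | O-bis[(+)-isopinocampheyl]boryl aldolate of F2 | C=C([C@H](OB([C@H]2C[C@H]3C[C@@H]([C@@H]2C)C3(C)C)[C@H]2C[C@H]3C[C@@H]([C@@H]2C)C3(C)C)[C@@H](C)C(=O)CC)[C@H]1C(C)=CC(C)=C[C@@]1(C)c1oc(OC)c(C)c(=O)c1C
F2 | step 9 | (4R,5R)-5-hydroxy-6-[6-(6-methoxy-3,5-dimethyl-4-oxo-4H-pyran-2-yl)-2,4,6-trimethylcyclohexa-2,4-dien-1-yl]-4-methylhept-6-en-3-one (diene aldol, side chain cis to the pyranone) | C=C([C@H](O)[C@@H](C)C(=O)CC)[C@H]1C(C)=CC(C)=C[C@@]1(C)c1oc(OC)c(C)c(=O)c1C
F3 | step 6 | 6-(trans-4-hydroxy-1,3,5-trimethylcyclohexa-2,5-dien-1-yl)-2-methoxy-3,5-dimethyl-4H-pyran-4-one (hydroxyl trans to the pyranone) | O[C@H]1C(C)=C[C@](C)(c2oc(OC)c(C)c(=O)c2C)C=C1C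
F4 | step 6 | cis-4-(6-methoxy-3,5-dimethyl-4-oxo-4H-pyran-2-yl)-2,4,6-trimethylcyclohexa-2,5-dien-1-yl 4-nitrobenzoate | O=C(O[C@@H]1C(C)=C[C@](C)(c2oc(OC)c(C)c(=O)c2C)C=C1C)c1ccc(cc1)[N+](=O)[O-]
F5 | step 8 | 6-[cis-4-(ethenyloxy)-1,3,5-trimethylcyclohexa-2,5-dien-1-yl]-2-methoxy-3,5-dimethyl-4H-pyran-4-one | C=CO[C@@H]1C(C)=C[C@](C)(c2oc(OC)c(C)c(=O)c2C)C=C1C
F6 | step 8 | rac-2-[6-(6-methoxy-3,5-dimethyl-4-oxo-4H-pyran-2-yl)-2,4,6-trimethylcyclohexa-2,4-dien-1-yl]acetaldehyde (side chain cis to the pyranone) | O=CC[C@H]1C(C)=CC(C)=C[C@@]1(C)c1oc(OC)c(C)c(=O)c1C
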